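**Plan**
- Retrosynthetic cuts, with C1' as the chain carbon on pyrrole C5 and C19' as the methyl end: (i) pyrrole C2–CHO (Vilsmeier–Haack), (ii) chain C7'–C8' (decarboxylative radical coupling), (iii) pyrrole C5–C1' (acylation).
- Forward order: the pyrrole ring is bought as 1-tosylpyrrole and acylated with a C8 half ester. The freed acid is joined to tridecanoic acid at a platinum anode (C7 + C12 = C19). Both helpers then leave in one pot, and C2 is formylated last.
- Enabling feature: C7' and C8' are unbranched, unfunctionalised CH2 groups, so each maps onto a primary radical and hence onto a free carboxylic acid with one more carbon. The only anodically fragile part is the five-membered pyrrole ring with its C1'H2 group. It is masked as the N1-sulfonamide and the C1' ketone.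
- Stereochemistry: the target has no stereocentre and no stereogenic double bond, so nothing has to be set.

Key step: step 3

Remark: the SMILES holds no stereodescriptor and the molecule is achiral, so the demand for a single enantiomer is met by the constitution alone.

**Step 1**
Reactants: 1 1-tosyl-1H-pyrrole (commercial); 2 8-(benzyloxy)-8-oxooctanoic acid (suberic acid monobenzyl ester, commercial)
Product: 4 benzyl 8-oxo-8-(1-tosyl-1H-pyrrol-2-yl)octanoate, via acyl trifluoroacetate 3 (not isolated)
Conditions: 2 (1.3 equiv), (CF3CO)2O (4 equiv), CH2Cl2, rt; aq. NaHCO3 wash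
Reagents that add atoms: trifluoroacetic anhydride, O=C(OC(=O)C(F)(F)F)C(F)(F)F (its CF3CO unit is held only in 3 and is gone in 4)
Why: Lewis-acid-free Friedel–Crafts acylation by the mixed anhydride 3, a reaction type known to acylate N-sulfonylpyrroles at C2, should tolerate the benzyl ester because trifluoroacetic acid at room temperature does not cleave it, and it brings together the two electron-withdrawing helpers (N1-Ts, C1'=O) that the key step needs.

**Step 2**
Reactants: 4 benzyl 8-oxo-8-(1-tosyl-1H-pyrrol-2-yl)octanoate
Product: 5 8-oxo-8-(1-tosyl-1H-pyrrol-2-yl)octanoic acid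
Conditions: H2 (1 atm), 10% Pd/C, EtOAc, rt
Reagents that add atoms: none
Why: Catalytic hydrogenolysis of a benzyl ester is neutral, so the base-labile N-tosyl group stays, and at 1 atm over Pd/C neither the electron-poor pyrrole ring nor its conjugated ketone should be reduced.

**Step 3**
Reactants: 5 8-oxo-8-(1-tosyl-1H-pyrrol-2-yl)octanoic acid; 6 tridecanoic acid (commercial)
Product: 7 1-(1-tosyl-1H-pyrrol-2-yl)nonadecan-1-one
Conditions: Pt anode, Pt cathode, undivided cell, constant current (ca. 0.2 A cm−2), occasional polarity reversal; 6 (5 equiv), NaOMe (5 mol % of total CO2H), MeOH, 45 °C, stopped when 5 is consumed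
Reagents that add atoms: none
Why: Mixed Kolbe electrolysis: at the platinum anode both carboxylates lose one electron and then CO2, so the primary 7-oxo-7-(1-tosylpyrrol-2-yl)heptyl radical and the dodecyl radical arise side by side at high concentration in the anode layer and combine to the C7'–C8' bond, while protons are discharged to H2 at the Pt cathode at a potential far from that needed to reduce the ketone or the sulfonamide. The closest known reaction type is the cross-Kolbe chain extension of a fatty acid with an ω-functionalised (keto, ester or aryl) alkanoic acid, which is classical for CH2–CH2 bonds between two unbranched primary radicals. No ring is closed and no stereocentre is formed. The step needs oxidation of the carboxylate in preference to the pyrrole ring: the N1-sulfonyl group and the C1' carbonyl group together turn the π-excessive ring into an electron-poor one and replace the easily oxidised pyrrolic CH2, the tosyl unit is itself anodically inert, and the adsorbed carboxylate layer at high current density shields the rest of the molecule. It needs the radical and not the cation (Hofer–Moest) pathway, which unbranched primary radicals without an α-donor, smooth Pt, weakly acidic methanol and high current density secure, and the six-CH2 spacer makes any attack of the radical on the ketone or the ring a medium-ring process that should not compete with coupling. Cross- over homocoupling is only statistical, so the cheap acid 6 is used in fivefold excess, and the non-polar hydrocarbon dimer should be easy to separate from the polar ketone 7.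

**Step 4**
Reactants: 7 1-(1-tosyl-1H-pyrrol-2-yl)nonadecan-1-one
Product: 10 2-nonadecyl-1H-pyrrole, via N-H ketone 8 (not isolated), via hydrazone 9 (not isolated)
Conditions: (i) KOH (6 equiv), diethylene glycol, 100 °C; (ii) N2H4·H2O (10 equiv), 130 °C, then distil off H2O/N2H4, 195–200 °C, N2 atmosphere
Reagents that add atoms: hydrazine (used as hydrate), NN (its N2 unit is held only in 9 and is gone in 10)
Why: Hydroxide first cleaves the activated N-sulfonyl bond of the 2-acylpyrrole and the Wolff–Kishner reduction (Huang-Minlon procedure), classical for 2-acylpyrroles, then takes hydrazone 9 to the CH2 group with loss of N2, so that both helpers leave in one pot from a molecule that holds no other base- or heat-sensitive group.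

**Step 5**
Reactants: 10 2-nonadecyl-1H-pyrrole
Product: 12 5-nonadecyl-1H-pyrrole-2-carbaldehyde, via iminium ion 11 (not isolated)
Conditions: POCl3 (1.1 equiv), DMF (1.2 equiv), ClCH2CH2Cl, 0 °C to rt; then aq. NaOAc, reflux
Reagents that add atoms: N,N-dimethylformamide, CN(C)C=O (formyl carbon); water, O (aldehyde oxygen)
Why: Vilsmeier–Haack formylation of a 2-alkylpyrrole should go to the only free α-position (C5 of 10, which becomes C2 of the target) because the σ-complex there is the best stabilised, and the deactivating iminium group in 11 stops a second formylation before hydrolysis sets the aldehyde free.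

**Compound list**
1 | 1-tosyl-1H-pyrrole | Cc1ccc(cc1)S(=O)(=O)n1cccc1 | starting material
2 | 8-(benzyloxy)-8-oxooctanoic acid | OC(=O)CCCCCCC(=O)OCc1ccccc1 | starting material
3 | benzyl 8-oxo-8-(2,2,2-trifluoroacetoxy)octanoate (mixed anhydride) | FC(F)(F)C(=O)OC(=O)CCCCCCC(=O)OCc1ccccc1 | intermediate
4 | benzyl 8-oxo-8-(1-tosyl-1H-pyrrol-2-yl)octanoate | Cc1ccc(cc1)S(=O)(=O)n1cccc1C(=O)CCCCCCC(=O)OCc1ccccc1 | intermediate
5 | 8-oxo-8-(1-tosyl-1H-pyrrol-2-yl)octanoic acid | Cc1ccc(cc1)S(=O)(=O)n1cccc1C(=O)CCCCCCC(=O)O | intermediate
6 | tridecanoic acid | CCCCCCCCCCCCC(=O)O | starting material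
7 | 1-(1-tosyl-1H-pyrrol-2-yl)nonadecan-1-one | Cc1ccc(cc1)S(=O)(=O)n1cccc1C(=O)CCCCCCCCCCCCCCCCCC | intermediate
8 | 1-(1H-pyrrol-2-yl)nonadecan-1-one | O=C(CCCCCCCCCCCCCCCCCC)c1ccc[nH]1 | intermediate
9 | 1-(1H-pyrrol-2-yl)nonadecan-1-one hydrazone | NN=C(CCCCCCCCCCCCCCCCCC)c1ccc[nH]1 | intermediate
10 | 2-nonadecyl-1H-pyrrole | CCCCCCCCCCCCCCCCCCCc1ccc[nH]1 | intermediate
11 | N,N-dimethyl-1-(5-nonadecyl-1H-pyrrol-2-yl)methaniminium ion | CCCCCCCCCCCCCCCCCCCc1ccc(C=[N+](C)C)[nH]1 | intermediate
12 | 5-nonadecyl-1H-pyrrole-2-carbaldehyde | CCCCCCCCCCCCCCCCCCCc1ccc(C=O)[nH]1 | target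

**Total step count:** 5. **Longest linear sequence:** 5.

**Steps most likely to fail**

1. **Step 3.** Three processes could go wrong.
   - The heteroaromatic ring may be oxidised at the anode and foul the electrode.
   - The primary radicals may be over-oxidised to cations.
   - Statistical homocoupling may consume the valuable acid.

   The fallback sets out from 5 and comes back at 7. Acid 5 is esterified with N-hydroxyphthalimide (N,N'-diisopropylcarbodiimide, cat. DMAP, CH2Cl2) to the redox-active ester 1,3-dioxoisoindolin-2-yl 8-oxo-8-(1-tosyl-1H-pyrrol-2-yl)octanoate F1. This ester is coupled with didodecylzinc F2, made from commercial dodecylmagnesium bromide and ZnCl2 in THF. The coupling runs under nickel catalysis (NiCl2·glyme, 4,4'-di-tert-butyl-2,2'-bipyridine, THF/DMF, rt). This known reductive decarboxylative alkyl–alkyl coupling forms the same C7'–C8' bond without any anodic potential. The organozinc reagent should leave the ketone and the sulfonamide untouched.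

2. **Step 1.** The acylation may be sluggish, or acid may promote migration of the acyl group from C2 to C3 during the long contact with trifluoroacetic acid. The fallback sets out from 2 and comes back at 4.
   - Acid 2 is turned with oxalyl chloride and cat. DMF (CH2Cl2) into benzyl 8-chloro-8-oxooctanoate F3.
   - F3 acylates pyrrol-1-ylmagnesium bromide F4 (from pyrrole and EtMgBr, Et2O/toluene, −40 to 0 °C) at C2, giving benzyl 8-oxo-8-(1H-pyrrol-2-yl)octanoate F5.
   - N-tosylation (NaH, TsCl, THF, 0 °C) then gives 4.

3. **Step 4.** Hydrazone formation may be incomplete for the poorly soluble long-chain ketone, azine formation may compete, and the electron-rich pyrrole may degrade thermally or oxidatively near 200 °C. The fallback sets out from 7 and comes back at 10.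
   - Ketone 7 is detosylated under mild conditions (NaOH, dioxane/H2O, rt) and ketone 8 is isolated.
   - NaBH4 in refluxing 2-propanol reduces 8 to racemic 1-(1H-pyrrol-2-yl)nonadecan-1-ol F6.
   - F6 loses water to the azafulvene 2-nonadecylidene-2H-pyrrole F7, which takes up a second hydride to give 10.

**Further compounds**
F1 | step 3 | 1,3-dioxoisoindolin-2-yl 8-oxo-8-(1-tosyl-1H-pyrrol-2-yl)octanoate | Cc1ccc(cc1)S(=O)(=O)n1cccc1C(=O)CCCCCCC(=O)ON1C(=O)c2ccccc2C1=O
F2 | step 3 | didodecylzinc | CCCCCCCCCCCC[Zn]CCCCCCCCCCCC
F3 | step 1 | benzyl 8-chloro-8-oxooctanoate | ClC(=O)CCCCCCC(=O)OCc1ccccc1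
F4 | step 1 | pyrrol-1-ylmagnesium bromide | Br[Mg]n1cccc1
F5 | step 1 | benzyl 8-oxo-8-(1H-pyrrol-2-yl)octanoate | O=C(CCCCCCC(=O)OCc1ccccc1)c1ccc[nH]1
F6 | step 4 | 1-(1H-pyrrol-2-yl)nonadecan-1-ol (racemic) | OC(CCCCCCCCCCCCCCCCCC)c1ccc[nH]1
F7 | step 4 | 2-nonadecylidene-2H-pyrrole | CCCCCCCCCCCCCCCCCCC=C1C=CC=N1
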